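**Retrosynthetic overview**
1. Feature: C2' of the piperidine ring is bonded to N1' and to C8 of ring A, so it is both α to nitrogen and benzylic, and C3' is the ring methylene beside it. A carbanion at C2' (the reverse of its usual iminium polarity) can therefore close the ring on a halide at C3'.
2. Ring C is opened last: C4–C4a (cycloacylation) and O1–C2 (oxa-Michael addition to ethyl phenylpropiolate) lead back to an (R)-2-arylpiperidine phenol. Its O1 oxygen travels as an isopropyl ether and the C5/C7 oxygens as methyl ethers.
3. Piperidine ring: C2'–C3' is disconnected to an N-Boc-N-(4-chlorobutyl)benzylamine. Sparteine-mediated benzylic lithiation and displacement of chloride close the ring and set (R)-C2'.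
4. The benzylamine is assembled from 2-hydroxy-4,6-dimethoxybenzaldehyde, 2-bromopropane, 4-aminobutan-1-ol and Boc2O.
5. Ring order: ring A and the 2-phenyl ring are bought; the piperidine ring is formed in step 4; the pyranone ring C in step 9.

Key step: step 4

Assumption: the closure of organolithium 11 is taken as invertive at the lithiated carbon (attack anti to the carbamate-chelated lithium), so 11 is drawn (S). The sense of induction of the sparteine enantiomers is assumed to carry over from the phenyl series to this 2,6-dialkoxyaryl substrate, the substituent ranking at C2' (N > aryl > CH2 > H) being the same.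

**Route**

Step 1
Reactants: 1 2-hydroxy-4,6-dimethoxybenzaldehyde; 2 2-bromopropane
Product: 3 2-isopropoxy-4,6-dimethoxybenzaldehyde
Conditions: K2CO3, KI (cat.), DMF, 70 °C
Reagents that add atoms: none
Why: Williamson ether synthesis: carbonate in DMF frees the phenoxide from its hydrogen bond to the aldehyde and it displaces bromide (via the iodide formed in situ) from the secondary halide, tagging the oxygen that becomes O1 with a group that can later be removed without touching the methyl ethers.

Step 2
Reactants: 3 2-isopropoxy-4,6-dimethoxybenzaldehyde; 4 4-aminobutan-1-ol; 5 di-tert-butyl dicarbonate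
Product: 8 tert-butyl (4-hydroxybutyl)(2-isopropoxy-4,6-dimethoxybenzyl)carbamate, via imine 6 (not isolated), via secondary amine 7 (not isolated)
Conditions: 4, MeOH, 3 Å sieves, rt; NaBH4, 0 °C; then 5, 0 °C → rt
Reagents that add atoms: none
Why: Reductive amination (imine condensation, then NaBH4 reduction of the C=N bond) followed in the same flask by N-acylation with Boc2O, which takes place only at the far more nucleophilic secondary amine and not at the primary alcohol; no acid is used, because the 2,4,6-trialkoxybenzyl–nitrogen bond is acid-labile.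

Step 3
Reactants: 8 tert-butyl (4-hydroxybutyl)(2-isopropoxy-4,6-dimethoxybenzyl)carbamate
Product: 10 tert-butyl (4-chlorobutyl)(2-isopropoxy-4,6-dimethoxybenzyl)carbamate, via mesylate 9 (not isolated)
Conditions: MsCl, Et3N, CH2Cl2, 0 °C; then LiCl, DMF, 50 °C
Reagents that add atoms: lithium chloride, [Li+].[Cl-]; methanesulfonyl chloride, CS(=O)(=O)Cl (its atoms stay only in 9)
Why: Mesylation of the primary alcohol and SN2 displacement of mesylate by chloride (Finkelstein-type exchange) under buffered, non-acidic conditions; chloride is the leaving group wanted for step 4 because, unlike bromide or iodide, it does not undergo halogen–lithium exchange with s-BuLi.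

Step 4
Reactants: 10 tert-butyl (4-chlorobutyl)(2-isopropoxy-4,6-dimethoxybenzyl)carbamate
Product: 12 tert-butyl (R)-2-(2-isopropoxy-4,6-dimethoxyphenyl)piperidine-1-carboxylate, via benzylic organolithium 11 (not isolated)
Conditions: s-BuLi (1.15 equiv), (+)-sparteine (1.2 equiv), toluene, −78 °C, slow warming to −40 °C; MeOH quench
Reagents that add atoms: sec-butyllithium, CCC(C)[Li] (its lithium stays only in 11)
Why: The Boc carbonyl binds the s-BuLi·(+)-sparteine complex and delivers the base to the adjacent benzylic CH2 (complex-induced proximity), so one of the two enantiotopic protons is removed to give the dipole-stabilised α-amino benzyllithium 11, whose carbanion then displaces chloride from the chain terminus in an intramolecular SN2 alkylation that forms C2'–C3'. The closest known reaction type is the sparteine-mediated asymmetric lithiation–cyclisation of N-Boc-N-(ω-chloroalkyl)benzylamines to N-Boc-2-aryl azacycles. The piperidine closes in the 6-exo-tet mode. The C2' stereocentre is controlled by the chiral diamine on lithium in the enantiodetermining deprotonation: (−)-sparteine leads to the (S) series of 2-aryl azacycles, so the (+)-enantiomer is used for (R), and toluene at −78 °C is chosen so that 11 closes before it can epimerise. The step needs benzylic rather than ring metalation (each of the two arene C–H bonds lies between two alkoxy groups); this is secured by the carbamate, which places the base next to the benzylic hydrogens while the ring hydrogens are meta to the side chain and out of its reach, by the non-coordinating solvent, and by the fact that any ring-lithiated material would simply return 10 on quench. Chloride as leaving group and only a slight excess of base guard against halogen–lithium exchange, elimination and removal of the remaining C2'–H of 12.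

Step 5
Reactants: 12 tert-butyl (R)-2-(2-isopropoxy-4,6-dimethoxyphenyl)piperidine-1-carboxylate
Product: 13 (R)-2-(2-isopropoxy-4,6-dimethoxyphenyl)-1-methylpiperidine
Conditions: LiAlH4, THF, reflux; H2O/aq NaOH work-up
Reagents that add atoms: none
Why: Hydride reduction of a carbamate to an N-methylamine: hydride adds to the Boc carbonyl, tert-butoxide leaves and the resulting formamide is reduced through its iminium ion, so the Boc carbon becomes the N-methyl carbon without acid, tert-butyl cations or formaldehyde ever meeting the electron-rich arene, and C2' is not touched.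

Step 6
Reactants: 13 (R)-2-(2-isopropoxy-4,6-dimethoxyphenyl)-1-methylpiperidine
Product: 14 (R)-3,5-dimethoxy-2-(1-methylpiperidin-2-yl)phenol
Conditions: BCl3 (3 equiv), CH2Cl2, −78 → 0 °C; MeOH, then aq NaHCO3
Reagents that add atoms: none
Why: Lewis-acid ether cleavage: after the amine is bound as its BCl3 adduct, further BCl3 activates the ethers and chloride removes the secondary isopropyl group much faster than a methyl group that has no chelating carbonyl neighbour, so only the phenol that becomes O1 is set free.

Step 7
Reactants: 14 (R)-3,5-dimethoxy-2-(1-methylpiperidin-2-yl)phenol; 15 ethyl 3-phenylprop-2-ynoate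
Product: 16 ethyl (Z)-3-{3,5-dimethoxy-2-[(R)-1-methylpiperidin-2-yl]phenoxy}-3-phenylprop-2-enoate
Conditions: Cs2CO3 (0.3 equiv), DMF, 50 °C
Reagents that add atoms: none
Why: Oxa-Michael addition: the phenoxide adds to the phenyl-bearing β-carbon of the ynoate and the vinyl anion is protonated anti, forming O1–C2 and giving mainly the Z enol ether (the geometry needed for ring closure, and in any case equilibrated by acid in step 9), while the tertiary amine cannot form a stable adduct.

Step 8
Reactants: 16 ethyl (Z)-3-{3,5-dimethoxy-2-[(R)-1-methylpiperidin-2-yl]phenoxy}-3-phenylprop-2-enoate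
Product: 17 (Z)-3-{3,5-dimethoxy-2-[(R)-1-methylpiperidin-2-yl]phenoxy}-3-phenylprop-2-enoic acid
Conditions: LiOH·H2O, THF/H2O, rt; HCl to pH 6–7
Reagents that add atoms: water (as hydroxide from LiOH·H2O), O
Why: Saponification of the ethyl ester by hydroxide (acyl substitution) at room temperature, mild enough to leave the β-aryloxy enol ether in place, should give the amino acid, which is isolated at its isoelectric point.

Step 9
Reactants: 17 (Z)-3-{3,5-dimethoxy-2-[(R)-1-methylpiperidin-2-yl]phenoxy}-3-phenylprop-2-enoic acid
Product: 18 5,7-dimethoxy-8-[(R)-1-methylpiperidin-2-yl]-2-phenyl-4H-chromen-4-one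
Conditions: P4O10 in MeSO3H (Eaton's reagent), 0 °C → rt; aq NaHCO3
Reagents that add atoms: none
Why: Intramolecular Friedel–Crafts acylation (the Ruhemann flavone closure): the activated carboxyl attacks the only free carbon ortho to the aryloxy oxygen, which is also ortho to one methoxy and para to the other, forming C4–C4a and closing the six-membered pyranone ring C, with the amine held as its ammonium ion and the acid equilibrating any E isomer.

Step 10
Reactants: 18 5,7-dimethoxy-8-[(R)-1-methylpiperidin-2-yl]-2-phenyl-4H-chromen-4-one
Product: 19 5,7-dihydroxy-8-[(R)-1-methylpiperidin-2-yl]-2-phenyl-4H-chromen-4-one (target)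
Conditions: BBr3 (6 equiv), CH2Cl2, −78 °C → rt; MeOH, then aq NaHCO3 to pH 8
Reagents that add atoms: none
Why: Lewis-acid demethylation: BBr3 binds the amine and the carbonyl first, then cleaves the C5 methyl ether with chelation assistance from C4=O and the C7 methyl ether through its bromoborane oxonium ion (bromide attack on methyl), and methanolysis of the borate esters releases both phenols without heating the benzylic stereocentre.

**Compound list**
1 | 2-hydroxy-4,6-dimethoxybenzaldehyde | COc1cc(O)c(C=O)c(OC)c1 | starting material
2 | 2-bromopropane | CC(C)Br | starting material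
3 | 2-isopropoxy-4,6-dimethoxybenzaldehyde | COc1cc(OC(C)C)c(C=O)c(OC)c1 | intermediate
4 | 4-aminobutan-1-ol | NCCCCO | starting material
5 | di-tert-butyl dicarbonate | CC(C)(C)OC(=O)OC(=O)OC(C)(C)C | starting material
6 | (E)-4-{[(2-isopropoxy-4,6-dimethoxyphenyl)methylidene]amino}butan-1-ol (imine, not isolated) | OCCCC/N=C/c1c(OC)cc(OC)cc1OC(C)C | intermediate
7 | 4-{[(2-isopropoxy-4,6-dimethoxyphenyl)methyl]amino}butan-1-ol (secondary amine, not isolated) | OCCCCNCc1c(OC)cc(OC)cc1OC(C)C | intermediate
8 | tert-butyl (4-hydroxybutyl)(2-isopropoxy-4,6-dimethoxybenzyl)carbamate | CC(C)(C)OC(=O)N(CCCCO)Cc1c(OC)cc(OC)cc1OC(C)C | intermediate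
9 | 4-[(tert-butoxycarbonyl)(2-isopropoxy-4,6-dimethoxybenzyl)amino]butyl methanesulfonate (mesylate, not isolated) | CC(C)(C)OC(=O)N(CCCCOS(C)(=O)=O)Cc1c(OC)cc(OC)cc1OC(C)C | intermediate
10 | tert-butyl (4-chlorobutyl)(2-isopropoxy-4,6-dimethoxybenzyl)carbamate | CC(C)(C)OC(=O)N(CCCCCl)Cc1c(OC)cc(OC)cc1OC(C)C | intermediate
11 | tert-butyl (4-chlorobutyl)[(S)-lithio(2-isopropoxy-4,6-dimethoxyphenyl)methyl]carbamate, as its (+)-sparteine complex (benzylic organolithium, not isolated) | CC(C)(C)OC(=O)N(CCCCCl)[C@@H]([Li])c1c(OC)cc(OC)cc1OC(C)C | intermediate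
12 | tert-butyl (R)-2-(2-isopropoxy-4,6-dimethoxyphenyl)piperidine-1-carboxylate | CC(C)(C)OC(=O)N1CCCC[C@@H]1c1c(OC)cc(OC)cc1OC(C)C | intermediate
13 | (R)-2-(2-isopropoxy-4,6-dimethoxyphenyl)-1-methylpiperidine | CN1CCCC[C@@H]1c1c(OC)cc(OC)cc1OC(C)C | intermediate
14 | (R)-3,5-dimethoxy-2-(1-methylpiperidin-2-yl)phenol | CN1CCCC[C@@H]1c1c(OC)cc(OC)cc1O | intermediate
15 | ethyl 3-phenylprop-2-ynoate (ethyl phenylpropiolate) | CCOC(=O)C#Cc1ccccc1 | starting material
16 | ethyl (Z)-3-{3,5-dimethoxy-2-[(R)-1-methylpiperidin-2-yl]phenoxy}-3-phenylprop-2-enoate | CCOC(=O)/C=C(\Oc1cc(OC)cc(OC)c1[C@H]1CCCCN1C)c1ccccc1 | intermediate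
17 | (Z)-3-{3,5-dimethoxy-2-[(R)-1-methylpiperidin-2-yl]phenoxy}-3-phenylprop-2-enoic acid | OC(=O)/C=C(\Oc1cc(OC)cc(OC)c1[C@H]1CCCCN1C)c1ccccc1 | intermediate
18 | 5,7-dimethoxy-8-[(R)-1-methylpiperidin-2-yl]-2-phenyl-4H-chromen-4-one | CN1CCCC[C@@H]1c1c(OC)cc(OC)c2c(=O)cc(-c3ccccc3)oc12 | intermediate
19 | 5,7-dihydroxy-8-[(R)-1-methylpiperidin-2-yl]-2-phenyl-4H-chromen-4-one | CN1CCCC[C@@H]1c1c(O)cc(O)c2c(=O)cc(-c3ccccc3)oc12 | target

**Step count**
Total steps: 10. Longest linear sequence: 10 steps (1 → 19).

**Steps most likely to fail**

1. Step 4. The six-membered closure is slower than the five-membered parent case, so the organolithium may epimerise before it cyclises and the enantiomeric purity would drop. The ortho alkoxy oxygens may also compete with the diamine for lithium, and metalation of the arene C–H bonds flanked by alkoxy groups may consume base. The fallback sets out from 3 and comes back to the route at 13; it makes the same C2'–C3' bond with normal polarity. Condensation of 3 with (S)-2-methylpropane-2-sulfinamide (Ti(OEt)4, THF, 60 °C) should give the N-sulfinyl imine F1. Addition of 4-chlorobutylmagnesium bromide (from 1-bromo-4-chlorobutane and Mg) in CH2Cl2 at −48 °C, through the closed chair transition state in which magnesium bridges the sulfinyl oxygen, should give the (R)-configured sulfinamide F2. NaH in DMF then closes the ring by N-alkylation to the N-sulfinylpiperidine F3. HCl in MeOH at 0 °C removes the auxiliary to give the free piperidine F4, and reductive methylation (aq CH2O, NaBH(OAc)3, 1,2-dichloroethane, rt) gives 13.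

2. Step 9. Before the acyl group is in place, the ring still carries two methoxy donors ortho and para to C2'. In the strongly acidic medium the protonated amine may ionise at the benzylic C2'–N bond, which would erode the configuration or open the piperidine. The fallback sets out from 14 and comes back at 18. Ortho-acetylation of 14 (Ac2O, BF3·OEt2, 60 °C; Friedel–Crafts/Fries, the amine held as its BF3 adduct and not as an ammonium leaving group) should give the acetophenone F5. Crossed Claisen condensation with methyl benzoate (NaH, DMF), the Baker–Venkataraman-type assembly, gives the 1,3-diketone F6. Cyclodehydration with catalytic H2SO4 in AcOH at 50 °C, now on a ring deactivated by the acyl group, gives 18.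

3. Step 10. Cleavage of the hindered C7 methyl ether next to the basic nitrogen may stop short under conditions mild enough for C2'. Forcing it risks epimerisation through retro-Mannich opening once the C7 hydroxyl is free. The fallback sets out from 18 and comes back at 19, and splits the double dealkylation into two events of different mechanism. BCl3 (CH2Cl2, −20 → 0 °C) should remove only the C5 methyl group, by chelation to the C4 carbonyl, giving the 5-hydroxy-7-methoxyflavone F7. Iodotrimethylsilane made in situ (Me3SiCl, NaI, MeCN, 60 °C) then cleaves the C7 ether by O-silylation and SN2 attack of iodide on the methyl carbon, and aqueous work-up gives 19.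

**Further compounds**
F1 | step 4 | (S,E)-N-[(2-isopropoxy-4,6-dimethoxyphenyl)methylidene]-2-methylpropane-2-sulfinamide | CC(C)(C)[S@](=O)/N=C/c1c(OC)cc(OC)cc1OC(C)C
F2 | step 4 | (S)-N-[(R)-5-chloro-1-(2-isopropoxy-4,6-dimethoxyphenyl)pentyl]-2-methylpropane-2-sulfinamide | CC(C)(C)[S@](=O)N[C@H](CCCCCl)c1c(OC)cc(OC)cc1OC(C)C
F3 | step 4 | (R)-1-[(S)-tert-butylsulfinyl]-2-(2-isopropoxy-4,6-dimethoxyphenyl)piperidine | CC(C)(C)[S@](=O)N1CCCC[C@@H]1c1c(OC)cc(OC)cc1OC(C)C
F4 | step 4 | (R)-2-(2-isopropoxy-4,6-dimethoxyphenyl)piperidine | N1CCCC[C@@H]1c1c(OC)cc(OC)cc1OC(C)C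
F5 | step 9 | 1-{2-hydroxy-4,6-dimethoxy-3-[(R)-1-methylpiperidin-2-yl]phenyl}ethan-1-one | CC(=O)c1c(OC)cc(OC)c([C@H]2CCCCN2C)c1O
F6 | step 9 | 1-{2-hydroxy-4,6-dimethoxy-3-[(R)-1-methylpiperidin-2-yl]phenyl}-3-phenylpropane-1,3-dione | O=C(CC(=O)c1c(OC)cc(OC)c([C@H]2CCCCN2C)c1O)c1ccccc1
F7 | step 10 | 5-hydroxy-7-methoxy-8-[(R)-1-methylpiperidin-2-yl]-2-phenyl-4H-chromen-4-one | CN1CCCC[C@@H]1c1c(OC)cc(O)c2c(=O)cc(-c3ccccc3)oc12
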